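**Retrosynthetic overview**
1. Bromophycolide A (28) comes from global desilylation of 27. Compound 27 is made in the last ring-forming step, an anodically generated Br⁺ transannular cyclization of the 1,5-diene in macrolactone 26, which forms the C2–C7 bond, C6–Br and the C2=C3 alkene.
2. Macrolactone 26 comes from Yamaguchi macrolactonization of the C14-OH seco-acid 24 (the first ring formed). The tertiary C15–OH is then converted to bromide with participation from the ester.
3. Seco-acid 24 is assembled by C9-enolate alkylation of methyl ketone 13 with allylic bromide 19. C10–Br is set by Felkin reduction followed by SN2 inversion.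
4. Ketone 13 comes from Seebach alkylation of the (R)-lactic acid dioxolanone 9 with iodide 7 (from (S)-malic acid); this sets C11 and C14. Bromide 19 comes from Ni cross-coupling of an aryl bromide with geranyl chloride, then SeO₂ oxidation of the E-methyl and bromination.

**Assumptions:**
- (R)-Lactic acid and (S)-malic acid are taken as commercial single enantiomers.
- The C6/C7 configuration is controlled by macrocyclic preorganization from C10, C11 and C14.
- Carbon numbering follows geranylgeranyl: C1 is the benzylic CH₂ and C15 is CMe₂Br.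

---

**Step 1**
Reactants: 1 (S)-malic acid; 2 pivaldehyde
Product: 3 2-[(2S,4S)-2-tert-butyl-5-oxo-1,3-dioxolan-4-yl]acetic acid (cis Seebach acetal)
Conditions: p-TsOH (cat.), pentane, reflux, Dean–Stark
Reagents that add atoms: none
Why: Acetalization of the α-hydroxy acid with pivaldehyde masks C1 and the C2–OH as a dioxolanone and retains the (S) centre (future C14).

**Step 2**
Reactants: 3
Product: 4 (2S,4S)-2-tert-butyl-4-(2-hydroxyethyl)-1,3-dioxolan-5-one
Conditions: BH₃·SMe₂, THF, 0 °C → rt
Reagents that add atoms: none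
Why: Borane reduces the free carboxylic acid chemoselectively in the presence of the acetal-ester, giving the C12 primary alcohol with C14 untouched.

**Step 3**
Reactants: 4
Product: 5 (3S)-2-methylpentane-2,3,5-triol
Conditions: MeMgBr (4 equiv), THF, −20 → 0 °C
Reagents that add atoms: methylmagnesium bromide, C[Mg]Br
Why: Double Grignard addition opens the dioxolanone, releases pivaldehyde and builds the C15 dimethyl carbinol (nucleophilic acyl substitution, then ketone addition).

**Step 4**
Reactants: 5
Product: 6 (3S)-5-iodo-2-methylpentane-2,3-diol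
Conditions: I₂, PPh₃, imidazole, CH₂Cl₂, 0 °C
Reagents that add atoms: iodine, II
Why: Appel-type iodination is selective for the primary alcohol, giving the C12 electrophile; no stereocentre is touched.

**Step 5**
Reactants: 6
Product: 7 (4S)-4-(2-iodoethyl)-2,2,5,5-tetramethyl-1,3-dioxolane
Conditions: 2,2-dimethoxypropane, PPTS (cat.), CH₂Cl₂, rt
Reagents that add atoms: 2,2-dimethoxypropane, COC(C)(C)OC
Why: The acetonide protects C14-OH/C15-OH and stops the diol from cyclizing onto the iodide in base (acetalization).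

**Step 6**
Reactants: 8 (R)-lactic acid; 2 pivaldehyde
Product: 9 (2R,5R)-2-tert-butyl-5-methyl-1,3-dioxolan-4-one
Conditions: p-TsOH (cat.), pentane, reflux, Dean–Stark
Reagents that add atoms: none
Why: Acetalization gives the cis Seebach dioxolanone that stores the lactate stereocentre (future C11) for self-regeneration of stereocentres.

**Step 7**
Reactants: 9; 7
Product: 10 (2R,5S)-2-tert-butyl-5-methyl-5-{2-[(4S)-2,2,5,5-tetramethyl-1,3-dioxolan-4-yl]ethyl}-1,3-dioxolan-4-one
Conditions: LDA, THF, −78 °C; then 7, DMPU, −78 → −30 °C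
Reagents that add atoms: none
Why: The planar enolate is alkylated trans to the tert-butyl group, so the new C12 substituent takes the place of the former α-H and the quaternary C11 is (S) (Seebach alkylation).

**Step 8**
Reactants: 10
Product: 11 (2S)-2-hydroxy-N-methoxy-N,2-dimethyl-4-[(4S)-2,2,5,5-tetramethyl-1,3-dioxolan-4-yl]butanamide
Conditions: MeNHOMe·HCl, i-PrMgCl, THF, −20 → 0 °C
Reagents that add atoms: N,O-dimethylhydroxylamine, CNOC
Why: The magnesium Weinreb amide attacks the dioxolanone carbonyl, ring-opens it and releases pivaldehyde; C11 is quaternary, so it cannot epimerize.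

**Step 9**
Reactants: 11
Product: 12 (3S)-3-hydroxy-3-methyl-5-[(4S)-2,2,5,5-tetramethyl-1,3-dioxolan-4-yl]pentan-2-one
Conditions: MeMgBr (3 equiv), THF, 0 °C
Reagents that add atoms: methylmagnesium bromide, C[Mg]Br
Why: Weinreb ketone synthesis supplies the C9 methyl group, which becomes the enolizable carbon.

**Step 10**
Reactants: 12
Product: 13 (3S)-3-methyl-3-(triethylsilyloxy)-5-[(4S)-2,2,5,5-tetramethyl-1,3-dioxolan-4-yl]pentan-2-one
Conditions: TESOTf, 2,6-lutidine, CH₂Cl₂, −78 °C
Reagents that add atoms: triethylsilyl triflate, CC[Si](CC)(CC)OS(=O)(=O)C(F)(F)F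
Why: Silylation removes the chelating hydroxyl so the later hydride reduction proceeds by the non-chelation Felkin–Anh mode.

**Step 11**
Reactants: 14 methyl 3-bromo-4-hydroxybenzoate
Product: 15 methyl 3-bromo-4-(tert-butyldimethylsilyloxy)benzoate
Conditions: TBSCl, imidazole, DMF, rt
Reagents that add atoms: tert-butyldimethylsilyl chloride, CC(C)(C)[Si](C)(C)Cl
Why: The TBS ether masks the phenol and deactivates the ring toward later Br⁺ chemistry (silylation).

**Step 12**
Reactants: 15; 16 geranyl chloride ((2E)-1-chloro-3,7-dimethylocta-2,6-diene)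
Product: 17 methyl 3-[(2E)-3,7-dimethylocta-2,6-dienyl]-4-(TBSO)benzoate
Conditions: NiBr₂·diglyme, 4,4′-di-tBu-bipyridine, Mn, TMSCl (cat.), DMA, 40 °C
Reagents that add atoms: none
Why: Ni-catalysed aryl–allyl cross-electrophile coupling occurs at the unhindered allylic terminus and keeps the E alkene (no new stereocentre).

**Step 13**
Reactants: 17
Product: 18 methyl 4-(TBSO)-3-[(2E,6E)-8-hydroxy-3,7-dimethylocta-2,6-dienyl]benzoate
Conditions: SeO₂ (0.3 equiv), TBHP, salicylic acid (cat.), CH₂Cl₂, rt
Reagents that add atoms: selenium dioxide, O=[Se]=O (with TBHP, CC(C)(C)OO, as reoxidant)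
Why: Riley allylic oxidation (ene/[2,3] sequence) hydroxylates the terminal E-methyl of the more electron-rich alkene selectively.

**Step 14**
Reactants: 18
Product: 19 methyl 3-[(2E,6E)-8-bromo-3,7-dimethylocta-2,6-dienyl]-4-(TBSO)benzoate
Conditions: CBr₄, PPh₃, CH₂Cl₂, 0 °C
Reagents that add atoms: carbon tetrabromide, BrC(Br)(Br)Br
Why: Appel bromination of the primary allylic alcohol by SN2 gives the C8 electrophile with both alkenes unchanged.

**Step 15**
Reactants: 13; 19
Product: 20 ketone with the aryl-C1–C8 dienyl chain joined to C9–C10(=O)–C11(Me)(OTES)–C12–C13–C14 acetonide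
Conditions: LDA (1.05 equiv), THF, −78 °C; then 19, DMPU, −78 → −40 °C
Reagents that add atoms: none
Why: The methyl ketone has only one enolizable side (C11 is quaternary), so the kinetic enolate is alkylated SN2 by allylic bromide 19 and C8–C9 forms without touching any stereocentre.

**Step 16**
Reactants: 20
Product: 21 secondary alcohol, (10S)-C10–OH
Conditions: L-Selectride, THF, −78 °C
Reagents that add atoms: none
Why: Felkin–Anh addition of hydride anti to the α-OTES group and past the small methyl group sets (10S,11S), with C10 controlled by the lactate-derived C11.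

**Step 17**
Reactants: 21
Product: 22 (10R)-bromide
Conditions: Tf₂O, pyridine, CH₂Cl₂, −78 °C; then Bu₄NBr, DMF, 40 °C
Reagents that add atoms: tetrabutylammonium bromide, CCCC[N+](CCCC)(CCCC)CCCC.[Br-]
Why: SN2 displacement of the secondary triflate inverts C10 from (S) to (R) (triflate activation, then halide substitution).

**Step 18**
Reactants: 22
Product: 23 diol, C14-OH and C15-OH free
Conditions: PPTS, MeOH, 45 °C
Reagents that add atoms: none
Why: Mild acid methanolysis removes the strained tetramethyl-dioxolane while the tertiary TES and aryl TBS ethers survive.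

**Step 19**
Reactants: 23
Product: 24 seco-acid
Conditions: Me₃SnOH, 1,2-dichloroethane, 70 °C
Reagents that add atoms: trimethyltin hydroxide, C[Sn](C)(C)O
Why: Neutral organotin hydrolysis cleaves the methyl ester without cleaving the aryl silyl ether or forming epoxide from the bromide.

**Step 20**
Reactants: 24
Product: 25 macrolactone with C14 ester and C15 tertiary OH
Conditions: 2,4,6-Cl₃C₆H₂COCl, Et₃N, THF, rt; then DMAP, toluene, 80 °C, 0.002 M (syringe pump)
Reagents that add atoms: none
Why: Yamaguchi macrolactonization esterifies the secondary C14-OH selectively over the tertiary C15-OH, with C14 retained.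

**Step 21**
Reactants: 25
Product: 26 macrolactone with C15–Br
Conditions: Tf₂O, 2,6-di-tert-butyl-4-methylpyridine, CH₂Cl₂, −78 °C; then Bu₄NBr, −78 → 0 °C
Reagents that add atoms: tetrabutylammonium bromide, CCCC[N+](CCCC)(CCCC)CCCC.[Br-]
Why: The tertiary triflate ionizes with participation by the C14 ester (dioxolenium) and bromide opens it at the tertiary carbon, so C14 is retained (Kolb–Sharpless-type acyloxonium opening).

**Step 22**
Reactants: 26
Product: 27 silyl-protected bromophycolide A
Conditions: Bu₄NBr (2.5 equiv), 2,6-di-tert-butyl-4-methylpyridine, HFIP/CH₂Cl₂ 1:4, graphite(+)/Pt(−), undivided cell, 3 mA, 25 °C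
Reagents that add atoms: tetrabutylammonium bromide, CCCC[N+](CCCC)(CCCC)CCCC.[Br-] (Br⁻ is anodically oxidized to the Br⁺ equivalent)
Why: Proposed new method: anodic oxidation of bromide generates Br₂/Br⁺ that forms a bromonium on the C6=C7 alkene, which the C2=C3 alkene attacks across the macrocycle in a chair-like, anti-addition fashion to set C6/C7 (the C10/C11/C14 stereocentres fix the macrocycle conformation) before loss of H⁺ from C2 gives the tetrasubstituted alkene, with H⁺ reduced at the cathode; the closest known reaction types are Snider-type BDSB bromonium-initiated polyene cyclizations and anodic Br⁻ oxidation for bromoetherification, but an oxidant-free electrochemical version in a macrolactone has not been shown.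

**Step 23**
Reactants: 27
Product: 28 bromophycolide A
Conditions: HF·pyridine, pyridine, THF, 0 → 25 °C
Reagents that add atoms: none
Why: Fluoride-mediated desilylation in buffered, non-basic medium removes the aryl TBS and tertiary TES groups without forming epoxide from the β-bromo alcohol.

---

**Compound list**
1 | (S)-malic acid | OC(=O)C[C@H](O)C(=O)O | starting material
2 | pivaldehyde | CC(C)(C)C=O | starting material
3 | 2-[(2S,4S)-2-tert-butyl-5-oxo-1,3-dioxolan-4-yl]acetic acid | OC(=O)C[C@@H]1O[C@H](C(C)(C)C)OC1=O | intermediate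
4 | (2S,4S)-2-tert-butyl-4-(2-hydroxyethyl)-1,3-dioxolan-5-one | OCC[C@@H]1O[C@H](C(C)(C)C)OC1=O | intermediate
5 | (3S)-2-methylpentane-2,3,5-triol | CC(C)(O)[C@@H](O)CCO | intermediate
6 | (3S)-5-iodo-2-methylpentane-2,3-diol | CC(C)(O)[C@@H](O)CCI | intermediate
7 | (4S)-4-(2-iodoethyl)-2,2,5,5-tetramethyl-1,3-dioxolane | CC1(C)O[C@@H](CCI)C(C)(C)O1 | intermediate
8 | (R)-lactic acid | C[C@@H](O)C(=O)O | starting material
9 | (2R,5R)-2-tert-butyl-5-methyl-1,3-dioxolan-4-one | C[C@H]1O[C@@H](C(C)(C)C)OC1=O | intermediate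
10 | (2R,5S)-2-tert-butyl-5-methyl-5-{2-[(4S)-2,2,5,5-tetramethyl-1,3-dioxolan-4-yl]ethyl}-1,3-dioxolan-4-one | C[C@@]1(CC[C@@H]2OC(C)(C)OC2(C)C)O[C@@H](C(C)(C)C)OC1=O | intermediate
11 | (2S)-2-hydroxy-N-methoxy-N,2-dimethyl-4-[(4S)-2,2,5,5-tetramethyl-1,3-dioxolan-4-yl]butanamide | CON(C)C(=O)[C@@](C)(O)CC[C@@H]1OC(C)(C)OC1(C)C | intermediate
12 | (3S)-3-hydroxy-3-methyl-5-[(4S)-2,2,5,5-tetramethyl-1,3-dioxolan-4-yl]pentan-2-one | CC(=O)[C@@](C)(O)CC[C@@H]1OC(C)(C)OC1(C)C | intermediate
13 | (3S)-3-methyl-3-(triethylsilyloxy)-5-[(4S)-2,2,5,5-tetramethyl-1,3-dioxolan-4-yl]pentan-2-one | CC(=O)[C@@](C)(O[Si](CC)(CC)CC)CC[C@@H]1OC(C)(C)OC1(C)C | intermediate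
14 | methyl 3-bromo-4-hydroxybenzoate | COC(=O)c1ccc(O)c(Br)c1 | starting material
15 | methyl 3-bromo-4-(TBSO)benzoate | COC(=O)c1ccc(O[Si](C)(C)C(C)(C)C)c(Br)c1 | intermediate
16 | geranyl chloride | CC(C)=CCC/C(C)=C/CCl | starting material
17 | methyl 3-[(2E)-3,7-dimethylocta-2,6-dienyl]-4-(TBSO)benzoate | COC(=O)c1ccc(O[Si](C)(C)C(C)(C)C)c(C/C=C(\C)CCC=C(C)C)c1 | intermediate
18 | C8-allylic alcohol (E,E) | COC(=O)c1ccc(O[Si](C)(C)C(C)(C)C)c(C/C=C(\C)CC/C=C(\C)CO)c1 | intermediate
19 | C8-allylic bromide (E,E) | COC(=O)c1ccc(O[Si](C)(C)C(C)(C)C)c(C/C=C(\C)CC/C=C(\C)CBr)c1 | intermediate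
20 | C10 ketone, aryl-C1–C14 chain with C11 OTES and C14/C15 acetonide | COC(=O)c1ccc(O[Si](C)(C)C(C)(C)C)c(C/C=C(\C)CC/C=C(\C)CCC(=O)[C@@](C)(O[Si](CC)(CC)CC)CC[C@@H]2OC(C)(C)OC2(C)C)c1 | intermediate
21 | (10S)-alcohol | COC(=O)c1ccc(O[Si](C)(C)C(C)(C)C)c(C/C=C(\C)CC/C=C(\C)CC[C@H](O)[C@@](C)(O[Si](CC)(CC)CC)CC[C@@H]2OC(C)(C)OC2(C)C)c1 | intermediate
22 | (10R)-bromide | COC(=O)c1ccc(O[Si](C)(C)C(C)(C)C)c(C/C=C(\C)CC/C=C(\C)CC[C@@H](Br)[C@@](C)(O[Si](CC)(CC)CC)CC[C@@H]2OC(C)(C)OC2(C)C)c1 | intermediate
23 | C14/C15 diol | COC(=O)c1ccc(O[Si](C)(C)C(C)(C)C)c(C/C=C(\C)CC/C=C(\C)CC[C@@H](Br)[C@@](C)(O[Si](CC)(CC)CC)CC[C@H](O)C(C)(C)O)c1 | intermediate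
24 | seco-acid | OC(=O)c1ccc(O[Si](C)(C)C(C)(C)C)c(C/C=C(\C)CC/C=C(\C)CC[C@@H](Br)[C@@](C)(O[Si](CC)(CC)CC)CC[C@H](O)C(C)(C)O)c1 | intermediate
25 | macrolactone, C15–OH | O=C1O[C@H](C(C)(C)O)CC[C@](C)(O[Si](CC)(CC)CC)[C@H](Br)CC/C(C)=C/CC/C(C)=C/Cc2cc1ccc2O[Si](C)(C)C(C)(C)C | intermediate
26 | macrolactone, C15–Br | O=C1O[C@H](C(C)(C)Br)CC[C@](C)(O[Si](CC)(CC)CC)[C@H](Br)CC/C(C)=C/CC/C(C)=C/Cc2cc1ccc2O[Si](C)(C)C(C)(C)C | intermediate
27 | silyl-protected bromophycolide A | CC1=C2Cc3cc(ccc3O[Si](C)(C)C(C)(C)C)C(=O)O[C@H](C(C)(C)Br)CC[C@](C)(O[Si](CC)(CC)CC)[C@H](Br)CC[C@]2(C)[C@@H](Br)CC1 | intermediate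
28 | bromophycolide A | CC1=C2Cc3cc(ccc3O)C(=O)O[C@H](C(C)(C)Br)CC[C@](C)(O)[C@H](Br)CC[C@]2(C)[C@@H](Br)CC1 | target

---

**Totals:** 23 steps in total. The longest linear sequence is 18 steps (from (S)-malic acid, 1 → 3 → 4 → 5 → 6 → 7 → 10 → 11 → 12 → 13 → 20 → 21 → 22 → 23 → 24 → 25 → 26 → 27 → 28).

**Three steps most likely to fail**
1. **Step 22 (proposed new electrochemical cascade).** Risks are chemoselectivity among the alkenes, wrong C6/C7 diastereoselectivity, and loss of silyl groups in HFIP.
   - Fallback (known chemistry): change the order of ring formation. Run the BDSB (Et₂SBr·SbCl₅Br)–induced bromonium cyclization on the acyclic seco-ester 23/24, then close the macrolactone and separate C6/C7 diastereomers.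
2. **Step 17 (SN2 at the hindered C10 triflate).** The secondary carbon next to a quaternary centre may give elimination or no reaction.
   - Fallback: use a radical route instead. Convert the C10 alcohol to a xanthate or oxalate and do photochemical deoxygenative Br-atom transfer from BrCCl₃, letting the adjacent C11 stereocentre direct the bromine.
3. **Step 21 (C15–OH to C15–Br by ester participation).** Ionization may be transannular with the alkenes, or the ester may migrate.
   - Fallback: install C15–Br earlier on diol 23 by Kolb–Sharpless orthoester/acyl-bromide opening, giving C14-OAc/C15-Br. Remove the acetate by acidic methanolysis before the macrolactonization (Steps 19–20).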